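**Retrosynthetic overview**

- Feature: ring A is the enolised acyl-trione ring and ring B the arene. The bridge CH2, the ring A carbon that carries it and the neighbouring ring A carbonyl carbon lie ortho to a ring B phenol oxygen, so they are a 3-arylpropanoate lactone (a 3,4-dihydrocoumarin). The other ring A carbons (C–OH, CMe2, C–OH, acyl-bearing carbon) with the ring A butyryl chain are the enol lactone 3,3-dimethyl-6-propylpyran-2,4-dione.
- Key disconnection: two ring A bonds (bridge-bearing carbon to the enol carbon beside CMe2; butyryl-bearing carbon to the ring carbonyl) go back to the two lactone C–O bonds. The dihydrocoumarin enolate is acylated by the pyrandione (Claisen), and the freed diketone enolate closes ring A on the aryl lactone (Dieckmann).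
- Dihydrocoumarin: 2,5-dimethylresorcinol plus acrylic acid, then butyrylation of the one free ring B carbon and double silylation. The ring B butyryl group is thus in place before the cascade, masked as a silyl enol ether with no acidic hydrogen. Acylating the finished bridged dimer with a Lewis acid would put the bridge at risk (cleavage, cyclodehydration of the ortho phenol onto ring A).
- Pyrandione: terminal enol silane of 2-pentanone plus dimethylmalonyl dichloride.
- Ring order: ring B is bought; the two lactone rings are temporary and both open in the step that closes ring A, the only permanent ring made; one global desilylation ends the route.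

Key step: step 6

Remark: ring A is drawn throughout in the enol tautomer of the target SMILES (the tautomers interconvert). The silyl enol ether carried from step 3 to step 7 is drawn Z, the geometry expected from soft enolisation; its geometry has no bearing on the target.

**Step 1**
Reactants: 1 2,5-dimethylbenzene-1,3-diol (2,5-dimethylresorcinol); 2 acrylic acid
Product: 3 7-hydroxy-5,8-dimethyl-3,4-dihydro-2H-chromen-2-one
Conditions: Amberlyst 15 (sulfonic acid resin), toluene, 110 °C, Dean–Stark
Reagents that add atoms: none
Why: Acid-mediated Friedel–Crafts hydroarylation of the acrylate at the carbon ortho to one hydroxyl and para to the other, followed by lactonisation of the neighbouring phenol, is the usual way from resorcinols to 7-hydroxydihydrocoumarins, and the two open ring carbons of 1 are equivalent by symmetry, so only one lactone can form.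

**Step 2**
Reactants: 3 7-hydroxy-5,8-dimethyl-3,4-dihydro-2H-chromen-2-one; 4 butanoic acid
Product: 5 6-butanoyl-7-hydroxy-5,8-dimethyl-3,4-dihydro-2H-chromen-2-one
Conditions: BF3·OEt2 (excess), 90 °C; then aq. NaOAc, 50 °C
Reagents that add atoms: none
Why: BF3-promoted Friedel–Crafts acylation (Nencki/Fries type) can take place only at C6, the single unsubstituted ring carbon, which is activated by the ortho hydroxyl and the para lactone oxygen, and the aryl lactone should tolerate the acidic medium in which such lactones are themselves made.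

**Step 3**
Reactants: 5 6-butanoyl-7-hydroxy-5,8-dimethyl-3,4-dihydro-2H-chromen-2-one
Product: 6 7-(tert-butyldimethylsilyloxy)-6-[(Z)-1-(tert-butyldimethylsilyloxy)but-1-en-1-yl]-5,8-dimethyl-3,4-dihydro-2H-chromen-2-one
Conditions: TBSOTf (2.5 equiv), Et3N, CH2Cl2, 0 °C to rt
Reagents that add atoms: tert-butyldimethylsilyl trifluoromethanesulfonate, CC(C)(C)[Si](C)(C)OS(=O)(=O)C(F)(F)F
Why: Silyl triflate with an amine base silylates the phenol and, by soft enolisation (O-silylation of the carbonyl, then deprotonation), turns the out-of-plane aryl ketone into its silyl enol ether, so that the lactone CH2 is the only acidic C–H left for step 6; the aryl lactone should enolise far more slowly under these conditions.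

**Step 4**
Reactants: 7 pentan-2-one
Product: 8 2-(trimethylsilyloxy)pent-1-ene
Conditions: LiN(i-Pr)2, THF, −78 °C; Me3SiCl, −78 °C to rt
Reagents that add atoms: chlorotrimethylsilane, C[Si](C)(C)Cl
Why: Kinetic deprotonation of the methyl group by the hindered amide base and O-silylation of the enolate (kinetic silyl enol ether formation) should give the terminal enol silane, and the minor internal isomer can be removed by fractional distillation or after step 5.

**Step 5**
Reactants: 8 2-(trimethylsilyloxy)pent-1-ene; 9 2,2-dimethylpropanedioyl dichloride (dimethylmalonyl dichloride)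
Product: 11 3,3-dimethyl-6-propyl-2H-pyran-2,4(3H)-dione, via 2,2-dimethyl-3,5-dioxooctanoyl chloride 10 (not isolated)
Conditions: ZnCl2 (10 mol %), 9 (1.5 equiv), Et2O–CH2Cl2, −20 °C to rt, slow addition of 8; then Et3N, 0 °C
Reagents that add atoms: none
Why: Lewis-acid-catalysed C-acylation of the silyl enol ether by one acyl chloride group (Mukaiyama-type acylation, the way malonyl dichlorides give pyranones) gives 10, whose diketone enol oxygen then acylates at the second acyl chloride (6-exo-trig enol lactonisation, helped by the gem-dimethyl group); excess 9 and slow addition of 8 hold back double acylation.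

**Step 6**
Reactants: 6 7-(tert-butyldimethylsilyloxy)-6-[(Z)-1-(tert-butyldimethylsilyloxy)but-1-en-1-yl]-5,8-dimethyl-3,4-dihydro-2H-chromen-2-one; 11 3,3-dimethyl-6-propyl-2H-pyran-2,4(3H)-dione
Product: 14 2-butanoyl-6-{[3-[(Z)-1-(tert-butyldimethylsilyloxy)but-1-en-1-yl]-4-(tert-butyldimethylsilyloxy)-6-hydroxy-2,5-dimethylphenyl]methyl}-3,5-dihydroxy-4,4-dimethylcyclohexa-2,5-dien-1-one, via lactone lithium enolate 12 (not isolated), via acyclic triketo lactone 13 (not isolated)
Conditions: LiN(SiMe3)2 (2.1 equiv), THF, −78 °C; 11 (1.1 equiv, added slowly), −78 °C; AcOH (1.1 equiv), 4-(dimethylamino)pyridine (20 mol %), −78 to 45 °C; AcOH quench, aq. work-up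
Reagents that add atoms: none
Why: Proposed new method: the lithium enolate 12 adds to the enol-lactone carbonyl C2 of 11 and the tetrahedral adduct collapses with loss of the ring oxygen as a 1,3-diketone enolate (crossed Claisen acylation by an enol ester), giving 13, which the second equivalent of base holds as a bis-enolate so that no lactone enolate is lost by proton transfer to the acidic adduct. One equivalent of AcOH then returns the mono-enolate, whose doubly activated carbon (between the CMe2-flanked ketone and the propyl ketone) attacks the aryl lactone carbonyl and expels the ring B phenoxide, closing ring A by a 6-(enolexo)-exo-trig Dieckmann condensation. The closest known reactions are C-acylation of ester and lactone enolates by enol esters, Dieckmann closure onto aryl esters, and the base- or acyl-transfer-catalysed rearrangement of enol esters and enol lactones into 2-acylcyclohexane-1,3-diones; new is their coupling, so that two lactone C–O bonds are exchanged for two ring C–C bonds in one flask. No stereocentre is created, since C3 of 13 is lost on enolisation. The step needs attack at the lactone carbonyl of 11 and not at its C4 ketone or at C6: only the lactone adduct can collapse irreversibly, addition to the hindered ketone reverts, C6 is fully substituted and deactivated by the ring oxygen, the hard lithium enolate at −78 °C favours direct carbonyl addition, and 11 has no hydrogen between its carbonyls (C3 is quaternary) to quench the enolate. In the ring closure, C- versus O-acylation is kept reversible by the pyridine catalyst, and the strongly acidic enol-trione anion of 14 is the thermodynamic sink.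

**Step 7**
Reactants: 14 2-butanoyl-6-{[3-[(Z)-1-(tert-butyldimethylsilyloxy)but-1-en-1-yl]-4-(tert-butyldimethylsilyloxy)-6-hydroxy-2,5-dimethylphenyl]methyl}-3,5-dihydroxy-4,4-dimethylcyclohexa-2,5-dien-1-one
Product: 15 2-butanoyl-6-[(3-butanoyl-4,6-dihydroxy-2,5-dimethylphenyl)methyl]-3,5-dihydroxy-4,4-dimethylcyclohexa-2,5-dien-1-one (CNP0295128.0)
Conditions: HF·pyridine, THF, 0 °C to rt
Reagents that add atoms: none
Why: Fluoride-mediated desilylation (Si–F bond formation) frees the phenol and converts the silyl enol ether into the butyryl ketone by protonation at carbon, under mildly acidic conditions that should spare the enol-trione and the methylene bridge.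

**Compound list**

1 | 2,5-dimethylbenzene-1,3-diol (2,5-dimethylresorcinol) | Cc1cc(O)c(C)c(O)c1 | starting material
2 | acrylic acid | C=CC(=O)O | starting material
3 | 7-hydroxy-5,8-dimethyl-3,4-dihydro-2H-chromen-2-one | Cc1cc(O)c(C)c2OC(=O)CCc12 | intermediate
4 | butanoic acid | CCCC(=O)O | starting material
5 | 6-butanoyl-7-hydroxy-5,8-dimethyl-3,4-dihydro-2H-chromen-2-one | CCCC(=O)c1c(C)c2CCC(=O)Oc2c(C)c1O | intermediate
6 | 7-(tert-butyldimethylsilyloxy)-6-[(Z)-1-(tert-butyldimethylsilyloxy)but-1-en-1-yl]-5,8-dimethyl-3,4-dihydro-2H-chromen-2-one | CC/C=C(\O[Si](C)(C)C(C)(C)C)c1c(C)c2CCC(=O)Oc2c(C)c1O[Si](C)(C)C(C)(C)C | intermediate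
7 | pentan-2-one | CCCC(C)=O | starting material
8 | 2-(trimethylsilyloxy)pent-1-ene | CCCC(=C)O[Si](C)(C)C | intermediate
9 | 2,2-dimethylpropanedioyl dichloride (dimethylmalonyl dichloride) | CC(C)(C(=O)Cl)C(=O)Cl | starting material
10 | 2,2-dimethyl-3,5-dioxooctanoyl chloride | CCCC(=O)CC(=O)C(C)(C)C(Cl)=O | intermediate
11 | 3,3-dimethyl-6-propyl-2H-pyran-2,4(3H)-dione | CCCC1=CC(=O)C(C)(C)C(=O)O1 | intermediate
12 | lithium enolate of 6 (lithium 7-(tert-butyldimethylsilyloxy)-6-[(Z)-1-(tert-butyldimethylsilyloxy)but-1-en-1-yl]-5,8-dimethyl-4H-chromen-2-olate) | [Li+].CC/C=C(\O[Si](C)(C)C(C)(C)C)c1c(C)c2CC=C([O-])Oc2c(C)c1O[Si](C)(C)C(C)(C)C | intermediate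
13 | 7-(tert-butyldimethylsilyloxy)-6-[(Z)-1-(tert-butyldimethylsilyloxy)but-1-en-1-yl]-3-(2,2-dimethyl-3,5-dioxooctanoyl)-5,8-dimethyl-3,4-dihydro-2H-chromen-2-one (present as its lithium enolates; C3 configuration undefined and lost in step 6) | CC/C=C(\O[Si](C)(C)C(C)(C)C)c1c(C)c2CC(C(=O)C(C)(C)C(=O)CC(=O)CCC)C(=O)Oc2c(C)c1O[Si](C)(C)C(C)(C)C | intermediate
14 | 2-butanoyl-6-{[3-[(Z)-1-(tert-butyldimethylsilyloxy)but-1-en-1-yl]-4-(tert-butyldimethylsilyloxy)-6-hydroxy-2,5-dimethylphenyl]methyl}-3,5-dihydroxy-4,4-dimethylcyclohexa-2,5-dien-1-one | CC/C=C(\O[Si](C)(C)C(C)(C)C)c1c(C)c(CC2=C(O)C(C)(C)C(O)=C(C(=O)CCC)C2=O)c(O)c(C)c1O[Si](C)(C)C(C)(C)C | intermediate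
15 | 2-butanoyl-6-[(3-butanoyl-4,6-dihydroxy-2,5-dimethylphenyl)methyl]-3,5-dihydroxy-4,4-dimethylcyclohexa-2,5-dien-1-one | CCCC(=O)C1=C(O)C(C)(C)C(O)=C(Cc2c(C)c(C(=O)CCC)c(O)c(C)c2O)C1=O | target

**Step count**

Total step count: 7. Longest linear sequence: 5 steps (steps 1, 2, 3, 6, 7); the pyrandione branch adds steps 4 and 5.

**Steps most likely to fail**

1. Step 6 (the cascade, new as a method).
 - What may go wrong: loss of the lactone enolate by conjugate addition at C6 of 11, by proton abstraction from the allylic CH2 of its propyl group or by self-condensation of the lactone; and stalling after the first acylation, so that ring A is not closed.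
 - Fallback (known chemistry: the classical methylene bridging of an acylfilicinic acid with an acylresorcinol), setting out from 1 and 4 and coming back at 15. Compound 1 is C-butyrylated with 4 in BF3·OEt2 at 80 °C to 1-(2,4-dihydroxy-3,6-dimethylphenyl)butan-1-one F1. Phloroglucinol is acylated with butanoyl chloride and AlCl3 to 1-(2,4,6-trihydroxyphenyl)butan-1-one F2. Geminal C-dimethylation of F2 (MeI, NaOMe, MeOH) gives 2-butanoyl-3,5-dihydroxy-4,4-dimethylcyclohexa-2,5-dien-1-one F3. N,N-dimethylmethyleneiminium iodide converts F3 into the Mannich base 2-butanoyl-6-[(dimethylamino)methyl]-3,5-dihydroxy-4,4-dimethylcyclohexa-2,5-dien-1-one F4. On heating with F1 in dioxane, F4 loses dimethylamine to a methylene-trione that F1 captures at its one free ring carbon, giving 15.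

2. Step 5.
 - What may go wrong: double acylation of 9, slow C-acylation next to the quaternary carbon, protodesilylation of 8 by the acid set free, and carry-through of the internal enol silane from step 4 as an isomeric lactone.
 - Fallback, setting out from 7 and coming back at 11. Crossed Claisen condensation of 7 with dimethyl 2,2-dimethylpropanedioate (NaH, THF, reflux; acylation at the methyl group) gives methyl 2,2-dimethyl-3,5-dioxooctanoate F5. Saponification (LiOH, aq. THF) gives 2,2-dimethyl-3,5-dioxooctanoic acid F6. Cyclodehydration with (CF3CO)2O in CH2Cl2 at 0 °C closes the enol lactone 11.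

3. Step 3.
 - What may go wrong: incomplete enolisation of the hindered ketone, competing silylation at the lactone α-carbon, and hydrolytic loss of the silyl enol ether on silica gel or in the work-up of step 6.
 - Fallback, setting out from 3 and coming back at 15; the ring B butyryl group is brought in last. Compound 3 is O-silylated (TBSOTf, 2,6-lutidine, CH2Cl2) to 7-(tert-butyldimethylsilyloxy)-5,8-dimethyl-3,4-dihydro-2H-chromen-2-one F7. Under the conditions of step 6, F7 and 11 should give 2-butanoyl-6-{[4-(tert-butyldimethylsilyloxy)-2-hydroxy-3,6-dimethylphenyl]methyl}-3,5-dihydroxy-4,4-dimethylcyclohexa-2,5-dien-1-one F8. HF·pyridine then gives 2-butanoyl-6-[(2,4-dihydroxy-3,6-dimethylphenyl)methyl]-3,5-dihydroxy-4,4-dimethylcyclohexa-2,5-dien-1-one F9. Friedel–Crafts acylation of the single free ring B carbon of F9 with 4 in BF3·OEt2 (60 °C, then aq. NaOAc) gives 15.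

**Further compounds**

F1 | step 6 | 1-(2,4-dihydroxy-3,6-dimethylphenyl)butan-1-one | CCCC(=O)c1c(C)cc(O)c(C)c1O
F2 | step 6 | 1-(2,4,6-trihydroxyphenyl)butan-1-one | CCCC(=O)c1c(O)cc(O)cc1O
F3 | step 6 | 2-butanoyl-3,5-dihydroxy-4,4-dimethylcyclohexa-2,5-dien-1-one | CCCC(=O)C1=C(O)C(C)(C)C(O)=CC1=O
F4 | step 6 | 2-butanoyl-6-[(dimethylamino)methyl]-3,5-dihydroxy-4,4-dimethylcyclohexa-2,5-dien-1-one | CCCC(=O)C1=C(O)C(C)(C)C(O)=C(CN(C)C)C1=O
F5 | step 5 | methyl 2,2-dimethyl-3,5-dioxooctanoate | CCCC(=O)CC(=O)C(C)(C)C(=O)OC
F6 | step 5 | 2,2-dimethyl-3,5-dioxooctanoic acid | CCCC(=O)CC(=O)C(C)(C)C(=O)O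
F7 | step 3 | 7-(tert-butyldimethylsilyloxy)-5,8-dimethyl-3,4-dihydro-2H-chromen-2-one | Cc1cc(O[Si](C)(C)C(C)(C)C)c(C)c2OC(=O)CCc12
F8 | step 3 | 2-butanoyl-6-{[4-(tert-butyldimethylsilyloxy)-2-hydroxy-3,6-dimethylphenyl]methyl}-3,5-dihydroxy-4,4-dimethylcyclohexa-2,5-dien-1-one | CCCC(=O)C1=C(O)C(C)(C)C(O)=C(Cc2c(C)cc(O[Si](C)(C)C(C)(C)C)c(C)c2O)C1=O
F9 | step 3 | 2-butanoyl-6-[(2,4-dihydroxy-3,6-dimethylphenyl)methyl]-3,5-dihydroxy-4,4-dimethylcyclohexa-2,5-dien-1-one | CCCC(=O)C1=C(O)C(C)(C)C(O)=C(Cc2c(C)cc(O)c(C)c2O)C1=O
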